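**Plan**

- Retrosynthesis: the ring A C5–Cl bond and the silyl ether are cut first. Ring A bonds C3–C4 and C5–C6 are cut next, which returns a 2-pyrone and a ketene bis-silyl acetal. The pyrone is cut at C4–C5 and O1–C2 into an aryl acetoacetate and a methylmalonyl unit, and the depside C–O bond is cut last into the ring B phenol and acetylketene.
- Enabling feature: ring A atoms C1 (carboxyl), C2 (OMe), C3 (Me) and C6 (Me) are C5, C4, C3 and C6 of a 4-methoxy-3,6-dimethyl-2-pyrone-5-carboxylate. Ring A C4 (oxygen) and C5 (H, later Cl) are a two-carbon unit whose oxygen sits para to the carboxyl, which is where a ketene acetal places it.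
- Forward order: ring B phenol from atraric acid (O4 benzylation, O2 methylation, C5 bromination, Suzuki methylation, debenzylation), then acetoacetate, hydroxypyrone, methoxypyrone, ring A by cycloaddition with loss of CO2 and silanol, desilylation, chlorination.
- Stereochemistry: the target has no stereocentre, so nothing has to be controlled.

Key step: step 12

Remark: the bridgehead centres of the transient cycloadduct and the enolisable centres of the acylation intermediate arise as mixtures and disappear again, so all SMILES are written without stereodescriptors.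

**Route**

Step 1
Reactants: 1 atraric acid (methyl 2,4-dihydroxy-3,6-dimethylbenzoate)
Product: 2 methyl 4-(benzyloxy)-2-hydroxy-3,6-dimethylbenzoate
Conditions: BnBr (1.05 equiv), K2CO3, acetone, reflux
Reagents that add atoms: benzyl bromide, BrCc1ccccc1
Why: Williamson etherification should occur only at O4, because the 2-OH is held in a hydrogen bond to the ester carbonyl and is the less acidic and less nucleophilic phenol.

Step 2
Reactants: 2 methyl 4-(benzyloxy)-2-hydroxy-3,6-dimethylbenzoate
Product: 3 methyl 4-(benzyloxy)-2-methoxy-3,6-dimethylbenzoate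
Conditions: MeI, K2CO3, DMF, 60 °C
Reagents that add atoms: iodomethane, CI
Why: Williamson O-methylation of the remaining chelated phenol should go to completion with excess MeI in warm DMF, and nothing else in 2 is alkylated under these conditions.

Step 3
Reactants: 3 methyl 4-(benzyloxy)-2-methoxy-3,6-dimethylbenzoate
Product: 4 methyl 4-(benzyloxy)-5-bromo-2-methoxy-3,6-dimethylbenzoate
Conditions: NBS, MeCN, 0 °C → rt, dark
Reagents that add atoms: N-bromosuccinimide, O=C1CCC(=O)N1Br
Why: Electrophilic aromatic bromination can only occur at C5, the single free ring position (ortho to benzyloxy, para to methoxy), and the polar solvent and exclusion of light keep NBS away from the benzylic methyls.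

Step 4
Reactants: 4 methyl 4-(benzyloxy)-5-bromo-2-methoxy-3,6-dimethylbenzoate
Product: 5 methyl 4-(benzyloxy)-2-methoxy-3,5,6-trimethylbenzoate
Conditions: MeB(OH)2, Pd(OAc)2 (5 mol %), SPhos, K3PO4, toluene/H2O, 100 °C
Reagents that add atoms: methylboronic acid, CB(O)O
Why: Suzuki–Miyaura methylation with SPhos-ligated zerovalent palladium is the standard answer to electron-rich aryl bromides with two ortho substituents, and the hindered ester and the benzyl ether are inert to K3PO4.

Step 5
Reactants: 5 methyl 4-(benzyloxy)-2-methoxy-3,5,6-trimethylbenzoate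
Product: 6 methyl 4-hydroxy-2-methoxy-3,5,6-trimethylbenzoate (ring B phenol)
Conditions: H2 (1 atm), 10% Pd/C, EtOAc/MeOH, rt
Reagents that add atoms: none
Why: Hydrogenolysis of the benzyl aryl ether over Pd/C should free the 4-OH while the ester, the methyl ether and the arene stay untouched.

Step 6
Reactants: 6 methyl 4-hydroxy-2-methoxy-3,5,6-trimethylbenzoate; 7 2,2,6-trimethyl-4H-1,3-dioxin-4-one
Product: 9 methyl 2-methoxy-3,5,6-trimethyl-4-[(3-oxobutanoyl)oxy]benzoate, via acetylketene 8 (not isolated)
Conditions: 7 (2 equiv), o-xylene, 140 °C, acetone distilled off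
Reagents that add atoms: none
Why: Retro-[4+2] fragmentation of 7 releases acetone and acetylketene 8, and addition of the phenol O–H to it (acylketene trapping, an acetoacetylation) passes through a planar six-membered transition state that tolerates the two ortho methyls of 6.

Step 7
Reactants: 10 methylmalonic acid
Product: 11 methylmalonyl dichloride (2-methylpropanedioyl dichloride)
Conditions: SOCl2 (neat), 50 → 70 °C; distillation
Reagents that add atoms: thionyl chloride, O=S(Cl)Cl
Why: Acid chloride formation with thionyl chloride, as in the preparation of malonyl dichloride itself, should give the distillable dichloride with only gaseous by-products.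

Step 8
Reactants: 9 methyl 2-methoxy-3,5,6-trimethyl-4-[(3-oxobutanoyl)oxy]benzoate; 11 methylmalonyl dichloride
Product: 13 methyl 4-[(4-hydroxy-3,6-dimethyl-2-oxo-2H-pyran-5-carbonyl)oxy]-2-methoxy-3,5,6-trimethylbenzoate, via C-acylated acid chloride 12 (not isolated)
Conditions: 11 (1.3 equiv), ClCH2CH2Cl, rt → 60 °C, N2 sweep
Reagents that add atoms: none
Why: In this malonyl dichloride annulation of a β-keto ester, one acid chloride C-acylates the active methylene of 9 and the enol oxygen of the acetyl group attacks the second, which closes the lactone to the 4-hydroxy-2-pyrone-5-carboxylate with the methyl of 11 on C3.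

Step 9
Reactants: 13 methyl 4-[(4-hydroxy-3,6-dimethyl-2-oxo-2H-pyran-5-carbonyl)oxy]-2-methoxy-3,5,6-trimethylbenzoate
Product: 14 methyl 2-methoxy-4-[(4-methoxy-3,6-dimethyl-2-oxo-2H-pyran-5-carbonyl)oxy]-3,5,6-trimethylbenzoate
Conditions: Me2SO4, K2CO3, acetone, reflux
Reagents that add atoms: dimethyl sulfate, COS(=O)(=O)OC
Why: O-Alkylation of the vinylogous carboxylate of a 4-hydroxy-2-pyrone with the hard electrophile Me2SO4 and K2CO3 in acetone is the usual route to 4-methoxy-2-pyrones, and the anhydrous weak base leaves the aryl ester and the lactone intact.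

Step 10
Reactants: 15 sodium acetate (NaOAc); 16 tert-butyldimethylsilyl chloride
Product: 17 tert-butyldimethylsilyl acetate
Conditions: DMF, 40 °C; pentane extraction, distillation
Reagents that add atoms: none
Why: O-Silylation of the carboxylate by substitution at silicon should give the silyl ester, and the non-aqueous work-up avoids its hydrolysis.

Step 11
Reactants: 17 tert-butyldimethylsilyl acetate; 16 tert-butyldimethylsilyl chloride
Product: 19 1,1-bis(tert-butyldimethylsilyloxy)ethene, via lithium enolate 18 (not isolated)
Conditions: LiN(iPr)2, THF, −78 °C; then 16, DMPU, −78 °C → rt; distillation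
Reagents that add atoms: none
Why: Deprotonation of the silyl ester by LiN(iPr)2 gives lithium enolate 18, and silylation by the bulky TBSCl in the presence of DMPU should go on oxygen (ketene silyl acetal formation) and not on carbon.

Step 12
Reactants: 14 methyl 2-methoxy-4-[(4-methoxy-3,6-dimethyl-2-oxo-2H-pyran-5-carbonyl)oxy]-3,5,6-trimethylbenzoate; 19 1,1-bis(tert-butyldimethylsilyloxy)ethene
Product: 22 methyl 4-{[4-(tert-butyldimethylsilyloxy)-2-methoxy-3,6-dimethylbenzoyl]oxy}-2-methoxy-3,5,6-trimethylbenzoate, via bridged lactone cycloadduct 20 (not isolated), via cyclohexadiene silyl ketal 21 (not isolated)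
Conditions: 19 (4 equiv), o-xylene, 145 °C, sealed tube, Ar
Reagents that add atoms: none
Why: The methylene carbon of 19, the nucleophilic end of a very electron-rich alkene, bonds to pyrone C6 (the β-carbon of the C5 aryl ester, activated independently of the methoxy-damped lactone) while the acetal carbon bonds to C3, a [4+2] cycloaddition of inverse electron demand that gives the 2-oxabicyclo[2.2.2]octenone 20. Cycloreversion then expels CO2 to give cyclohexadiene 21, and 1,2-elimination of tert-butyldimethylsilanol across the CH2–C(OSi)2 bond, the only one possible because the other neighbour is the methyl-bearing sp2 carbon, aromatises ring A. The closest known reaction type is the cycloaddition, decarboxylation and alcohol-loss sequence of 2-pyrone-5-carboxylates (coumalates, isodehydroacetates) with ketene acetals, which gives para-alkoxybenzoates. Ring A is the one ring formed, closed by intermolecular [4+2] annulation through its bonds C3–C4 and C5–C6, with the bridged lactone as a transient second ring. No stereocentre remains, since the two bridgehead centres of 20 are racemic and are erased on aromatisation. The step needs regioselectivity (oxygen on C4, hydrogen on C5), secured by the polarity match between the methylene of 19 and C6 of 14, and enough diene electrophilicity despite the 4-methoxy donor, which the aryl ester at C5, the excess of 19 and the high temperature are meant to supply.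

Step 13
Reactants: 22 methyl 4-{[4-(tert-butyldimethylsilyloxy)-2-methoxy-3,6-dimethylbenzoyl]oxy}-2-methoxy-3,5,6-trimethylbenzoate
Product: 23 methyl 4-[(4-hydroxy-2-methoxy-3,6-dimethylbenzoyl)oxy]-2-methoxy-3,5,6-trimethylbenzoate
Conditions: Bu4NF, AcOH, THF, 0 °C
Reagents that add atoms: none
Why: Fluoride-induced cleavage of the aryl silyl ether is fast at 0 °C, and acetic acid buffers the phenoxide so that the depside ester is not attacked.

Step 14
Reactants: 23 methyl 4-[(4-hydroxy-2-methoxy-3,6-dimethylbenzoyl)oxy]-2-methoxy-3,5,6-trimethylbenzoate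
Product: 24 methyl 4-[(5-chloro-4-hydroxy-2-methoxy-3,6-dimethylbenzoyl)oxy]-2-methoxy-3,5,6-trimethylbenzoate (CNP0192286.0)
Conditions: SO2Cl2 (1.05 equiv), CH2Cl2, 0 °C, dark
Reagents that add atoms: sulfuryl chloride, O=S(=O)(Cl)Cl
Why: Electrophilic aromatic chlorination with SO2Cl2 should go to ring A C5, the only aromatic C–H in 23, which is ortho to the free phenol and para to the methoxy group, while ring B is fully substituted.

**Compound list**

1 | atraric acid (methyl 2,4-dihydroxy-3,6-dimethylbenzoate) | COC(=O)c1c(C)cc(O)c(C)c1O | starting material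
2 | methyl 4-(benzyloxy)-2-hydroxy-3,6-dimethylbenzoate | COC(=O)c1c(C)cc(OCc2ccccc2)c(C)c1O | intermediate
3 | methyl 4-(benzyloxy)-2-methoxy-3,6-dimethylbenzoate | COC(=O)c1c(C)cc(OCc2ccccc2)c(C)c1OC | intermediate
4 | methyl 4-(benzyloxy)-5-bromo-2-methoxy-3,6-dimethylbenzoate | COC(=O)c1c(C)c(Br)c(OCc2ccccc2)c(C)c1OC | intermediate
5 | methyl 4-(benzyloxy)-2-methoxy-3,5,6-trimethylbenzoate | COC(=O)c1c(C)c(C)c(OCc2ccccc2)c(C)c1OC | intermediate
6 | methyl 4-hydroxy-2-methoxy-3,5,6-trimethylbenzoate (ring B phenol) | COC(=O)c1c(C)c(C)c(O)c(C)c1OC | intermediate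
7 | 2,2,6-trimethyl-4H-1,3-dioxin-4-one | CC1=CC(=O)OC(C)(C)O1 | starting material
8 | acetylketene (3-oxobut-1-en-1-one), formed in the flask | CC(=O)C=C=O | intermediate
9 | methyl 2-methoxy-3,5,6-trimethyl-4-[(3-oxobutanoyl)oxy]benzoate | COC(=O)c1c(C)c(C)c(OC(=O)CC(C)=O)c(C)c1OC | intermediate
10 | methylmalonic acid | CC(C(=O)O)C(=O)O | starting material
11 | methylmalonyl dichloride | CC(C(Cl)=O)C(Cl)=O | intermediate
12 | C-acylated acid chloride: ring B ester of 2-acetyl-5-chloro-4-methyl-3,5-dioxopentanoic acid, formed in the flask as a tautomer mixture | COC(=O)c1c(C)c(C)c(OC(=O)C(C(C)=O)C(=O)C(C)C(Cl)=O)c(C)c1OC | intermediate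
13 | methyl 4-[(4-hydroxy-3,6-dimethyl-2-oxo-2H-pyran-5-carbonyl)oxy]-2-methoxy-3,5,6-trimethylbenzoate | CC1=C(C(=O)Oc2c(C)c(C)c(C(=O)OC)c(OC)c2C)C(O)=C(C)C(=O)O1 | intermediate
14 | methyl 2-methoxy-4-[(4-methoxy-3,6-dimethyl-2-oxo-2H-pyran-5-carbonyl)oxy]-3,5,6-trimethylbenzoate | CC1=C(C(=O)Oc2c(C)c(C)c(C(=O)OC)c(OC)c2C)C(OC)=C(C)C(=O)O1 | intermediate
15 | sodium acetate (NaOAc) | CC(=O)[O-].[Na+] | starting material
16 | tert-butyldimethylsilyl chloride | CC(C)(C)[Si](C)(C)Cl | starting material
17 | tert-butyldimethylsilyl acetate | CC(=O)O[Si](C)(C)C(C)(C)C | intermediate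
18 | lithium enolate of tert-butyldimethylsilyl acetate, formed in the flask | [Li+].C=C([O-])O[Si](C)(C)C(C)(C)C | intermediate
19 | 1,1-bis(tert-butyldimethylsilyloxy)ethene | C=C(O[Si](C)(C)C(C)(C)C)O[Si](C)(C)C(C)(C)C | intermediate
20 | bridged lactone cycloadduct: ring B ester of 8,8-bis(tert-butyldimethylsilyloxy)-5-methoxy-1,4-dimethyl-3-oxo-2-oxabicyclo[2.2.2]oct-5-ene-6-carboxylic acid, racemic, formed in the flask | CC12OC(=O)C(C)(C(OC)=C1C(=O)Oc1c(C)c(C)c(C(=O)OC)c(OC)c1C)C(O[Si](C)(C)C(C)(C)C)(O[Si](C)(C)C(C)(C)C)C2 | intermediate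
21 | cyclohexadiene silyl ketal: ring B ester of 4,4-bis(tert-butyldimethylsilyloxy)-6-methoxy-2,5-dimethylcyclohexa-1,5-diene-1-carboxylic acid, formed in the flask | CC1=C(OC)C(C(=O)Oc2c(C)c(C)c(C(=O)OC)c(OC)c2C)=C(C)CC1(O[Si](C)(C)C(C)(C)C)O[Si](C)(C)C(C)(C)C | intermediate
22 | methyl 4-{[4-(tert-butyldimethylsilyloxy)-2-methoxy-3,6-dimethylbenzoyl]oxy}-2-methoxy-3,5,6-trimethylbenzoate | COC(=O)c1c(C)c(C)c(OC(=O)c2c(C)cc(O[Si](C)(C)C(C)(C)C)c(C)c2OC)c(C)c1OC | intermediate
23 | methyl 4-[(4-hydroxy-2-methoxy-3,6-dimethylbenzoyl)oxy]-2-methoxy-3,5,6-trimethylbenzoate | COC(=O)c1c(C)c(C)c(OC(=O)c2c(C)cc(O)c(C)c2OC)c(C)c1OC | intermediate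
24 | methyl 4-[(5-chloro-4-hydroxy-2-methoxy-3,6-dimethylbenzoyl)oxy]-2-methoxy-3,5,6-trimethylbenzoate (CNP0192286.0) | COC(=O)c1c(C)c(C)c(OC(=O)c2c(C)c(Cl)c(O)c(C)c2OC)c(C)c1OC | target

**Count and risks**

Total step count: 14. Longest linear sequence: 11 steps (steps 1–6, 8, 9, 12, 13 and 14, from atraric acid).

Steps most likely to fail:

1. Step 12. Bond formation may be too slow: the 4-methoxy group donates into the lactone, the C5 ester is twisted out of conjugation by its two neighbours, and both diene termini are fully substituted. Meanwhile 19 may be used up by O-to-C silyl migration or protonolysis, or Michael addition at C6 may be followed by opening of the lactone instead of ring closure. The fallback sets out from 3 and 6 and takes ring A from atraric acid by the classical depside esterification. Compound 3 is saponified (KOH, aqueous DMSO, 100 °C) to 4-(benzyloxy)-2-methoxy-3,6-dimethylbenzoic acid F1. F1 and phenol 6 are joined with trifluoroacetic anhydride in toluene at room temperature to give the benzyl ether of the des-chloro depside, methyl 4-{[4-(benzyloxy)-2-methoxy-3,6-dimethylbenzoyl]oxy}-2-methoxy-3,5,6-trimethylbenzoate F2. Hydrogenolysis (H2, Pd/C, EtOAc) then gives 23, where the route is rejoined for step 14.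

2. Step 8. The acylation may go astray through O-acylation of the enol, oligomeric acylation by the bifunctional chloride, loss of HCl from 11 to a ketene that self-condenses, or HCl-promoted cleavage of the aryl acetoacetate. The fallback sets out from 11 and builds the pyrone on a simple ester, the substrate class for which the annulation is documented, and makes the depside bond afterwards. Commercial benzyl acetoacetate (CC(=O)CC(=O)OCc1ccccc1) and 11 in warm ClCH2CH2Cl should give benzyl 4-hydroxy-3,6-dimethyl-2-oxo-2H-pyran-5-carboxylate F3. Me2SO4 and K2CO3 in acetone convert it into benzyl 4-methoxy-3,6-dimethyl-2-oxo-2H-pyran-5-carboxylate F4. Brief hydrogenolysis over Pd/C, stopped after one equivalent of H2, frees 4-methoxy-3,6-dimethyl-2-oxo-2H-pyran-5-carboxylic acid F5. Esterification of F5 with phenol 6 by trifluoroacetic anhydride in toluene returns to the route at 14.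

3. Step 9. The ambident pyrone anion may be methylated at the lactone carbonyl oxygen, which leads to the isomeric 2-methoxy-4-pyranone, or at C3. The fallback sets out from 13 and replaces enolate alkylation by a Mitsunobu etherification (MeOH, PPh3, diisopropyl azodicarboxylate, THF, 0 °C → rt). There the pyrone is the acid partner and the methyl comes from an alkoxyphosphonium ion, a mode known to give 4-alkoxy-2-pyrones from 4-hydroxy-2-pyrones. It comes back to the route directly at 14 and makes no new compound (F0).

**Further compounds**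

F1 | step 12 | 4-(benzyloxy)-2-methoxy-3,6-dimethylbenzoic acid | OC(=O)c1c(C)cc(OCc2ccccc2)c(C)c1OC
F2 | step 12 | methyl 4-{[4-(benzyloxy)-2-methoxy-3,6-dimethylbenzoyl]oxy}-2-methoxy-3,5,6-trimethylbenzoate | COC(=O)c1c(C)c(C)c(OC(=O)c2c(C)cc(OCc3ccccc3)c(C)c2OC)c(C)c1OC
F3 | step 8 | benzyl 4-hydroxy-3,6-dimethyl-2-oxo-2H-pyran-5-carboxylate | CC1=C(C(=O)OCc2ccccc2)C(O)=C(C)C(=O)O1
F4 | step 8 | benzyl 4-methoxy-3,6-dimethyl-2-oxo-2H-pyran-5-carboxylate | CC1=C(C(=O)OCc2ccccc2)C(OC)=C(C)C(=O)O1
F5 | step 8 | 4-methoxy-3,6-dimethyl-2-oxo-2H-pyran-5-carboxylic acid | CC1=C(C(=O)O)C(OC)=C(C)C(=O)O1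
F0 | step 9 | none | none
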